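**Plan**

The target is (3R)-8-hydroxy-6-methoxy-3-(6-oxoundecyl)-3,4-dihydroisocoumarin; ring A is the benzene ring and ring B the lactone ring (C1, O2, C3, C4, C4a, C8a).
Retrosynthesis: put back the O8 methyl group and the side-chain dioxolane, take H2 off C3–C4, then cut ring B at C4a–C4 and O2–C3 into 2,4-dimethoxybenzoic acid and an α-keto sulfoxonium ylide. The ylide is cut at its C(=O)–CH bond (ester plus methylide) and the chain at the bond between the ketone carbon and the pentyl group (acid chloride plus Grignard reagent).
Enabling feature: C4a is the one unsubstituted ortho carbon of 2,4-dimethoxybenzoic acid (the other ortho carbon carries the methoxy group that ends up on C8), and C4 and C3 of ring B are the ylide carbon and the ketone carbon of the sulfoxonium ylide.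
Forward: the twelve-carbon keto ester chain is joined first (acylation, ketal, ylide), ring B is then fused onto ring A in one rhodium-catalysed C–H annulation, and hydrogenation, ketal hydrolysis and O8 demethylation finish the route.
Stereochemistry: the only stereocentre, C3 (R), comes from catalyst-controlled enantioselective hydrogenation of the C3=C4 bond of the isocoumarin.

Key step: step 4

Assumption: the facial sense of the hydrogenation catalyst is taken from 3-methylisocoumarins, whose C3 substituents rank in the same CIP order as here (O2 > C4 > side chain), and is to be confirmed on the first run.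

**Route**

Step 1
Reactants: 1 methyl 7-chloro-7-oxoheptanoate; 2 pentylmagnesium bromide
Product: 3 methyl 7-oxododecanoate
Conditions: 2 (1.05 equiv), Fe(acac)3 (3 mol %), THF, −78 °C
Reagents that add atoms: none
Why: Iron-catalysed acylation of a Grignard reagent by an acid chloride (Kochi-type cross-coupling) is far faster at −78 °C than addition to the methyl ester or to the ketone being formed, so the keto ester should be obtained without over-addition.

Step 2
Reactants: 3 methyl 7-oxododecanoate
Product: 4 methyl 6-(2-pentyl-1,3-dioxolan-2-yl)hexanoate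
Conditions: Me3SiOCH2CH2OSiMe3 (1.5 equiv), Me3SiOTf (5 mol %), CH2Cl2, −78 → −20 °C; pyridine quench
Reagents that add atoms: 1,2-bis(trimethylsilyloxy)ethane, C[Si](C)(C)OCCO[Si](C)(C)C
Why: Noyori ketalisation (silyl transfer driven by formation of hexamethyldisiloxane) converts the dialkyl ketone into its dioxolane under cold, aprotic conditions in which the methyl ester cannot transesterify.

Step 3
Reactants: 4 methyl 6-(2-pentyl-1,3-dioxolan-2-yl)hexanoate; 5 trimethylsulfoxonium iodide
Product: 7 1-(dimethyloxo-λ6-sulfanylidene)-7-(2-pentyl-1,3-dioxolan-2-yl)heptan-2-one, via dimethylsulfoxonium methylide 6 (not isolated)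
Conditions: 5 (3.2 equiv), KOtBu (3.0 equiv), THF, 65 °C, 2 h; then 4, 0 → 65 °C
Reagents that add atoms: none
Why: Corey–Chaykovsky-type acylation of the methylide by the ester, followed by deprotonation of the β-keto sulfoxonium salt, should give the stabilised keto ylide, which resists a second addition, while the dioxolane shields the chain ketone from epoxidation.

Step 4
Reactants: 7 1-(dimethyloxo-λ6-sulfanylidene)-7-(2-pentyl-1,3-dioxolan-2-yl)heptan-2-one; 8 2,4-dimethoxybenzoic acid
Product: 11 6,8-dimethoxy-3-[5-(2-pentyl-1,3-dioxolan-2-yl)pentyl]-1H-isochromen-1-one, via keto acid 9 (not isolated), via lactol 10 (not isolated)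
Conditions: 8 (1.5 equiv), [Cp*RhCl2]2 (2.5 mol %), AgSbF6 (10 mol %), NaOAc (1.0 equiv), 4 Å MS, ClCH2CH2Cl, 80 °C
Reagents that add atoms: none
Why: Acetate-assisted concerted metalation–deprotonation at the only free ortho C–H of 8 gives a five-membered carboxylate rhodacycle of trivalent rhodium; the ylide carbon of 7 binds the metal and loses dimethyl sulfoxide to form a rhodium carbene, and migratory insertion of the aryl group followed by protodemetalation creates C4a–C4 and releases keto acid 9. The carboxyl oxygen then adds to the ketone carbon in a 6-exo-trig closure (O2–C3, lactol 10), and loss of water gives the C3=C4 enol lactone, which completes ring B. The closest known reaction type is the carboxylate-directed C–H coupling of benzoic acids with α-keto sulfoxonium ylides or α-diazoketones under Cp*Rh or (p-cymene)Ru catalysis, which gives 3-substituted isocoumarins in one operation. No stereocentre is formed. The step needs site selectivity and a single carbene transfer, and both are fixed by the substrate, because C2 of the acid is blocked by the methoxy group that becomes the C8 substituent and only one ortho C–H exists. NaOAc and molecular sieves keep the medium buffered and dry, so the dioxolane should survive.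

Step 5
Reactants: 11 6,8-dimethoxy-3-[5-(2-pentyl-1,3-dioxolan-2-yl)pentyl]-1H-isochromen-1-one
Product: 12 (3R)-6,8-dimethoxy-3-[5-(2-pentyl-1,3-dioxolan-2-yl)pentyl]-3,4-dihydro-1H-isochromen-1-one
Conditions: precatalyst from Ru(2-methylallyl)2(cod) (5 mol %), (S,S)-SINpEt·HBF4 (10 mol %; SINpEt = 1,3-bis[(1S)-1-(naphthalen-1-yl)ethyl]imidazolidin-2-ylidene) and KOtBu (n-hexane, 70 °C); then 11, (S,S)-1,2-diphenylethylenediamine (5 mol %), H2 (50 bar), toluene, 25 °C
Reagents that add atoms: none
Why: Enantioselective homogeneous hydrogenation of the cyclic enol-ester double bond by a chiral NHC–diamine complex of divalent ruthenium is established for 3-alkylisocoumarins, including 8-methoxy members, so H2 should add across C3=C4 from the face chosen by the chiral ligand pocket (catalyst control) to give (3R)-12 with the ligand antipodes that lead to the (R)-3-methyl analogues (the mirror-image ligand pair is equally available), while the basic, aprotic medium leaves the dioxolane, the lactone carbonyl and the aryl ethers alone.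

Step 6
Reactants: 12 (3R)-6,8-dimethoxy-3-[5-(2-pentyl-1,3-dioxolan-2-yl)pentyl]-3,4-dihydro-1H-isochromen-1-one
Product: 13 (3R)-6,8-dimethoxy-3-(6-oxoundecyl)-3,4-dihydro-1H-isochromen-1-one
Conditions: 1 M aq HCl, THF, 23 °C
Reagents that add atoms: water, O
Why: Acid-catalysed ketal hydrolysis frees the chain ketone under conditions that do not open the lactone or touch C3, which is neither enolisable nor ionisable.

Step 7
Reactants: 13 (3R)-6,8-dimethoxy-3-(6-oxoundecyl)-3,4-dihydro-1H-isochromen-1-one
Product: 14 (3R)-8-hydroxy-6-methoxy-3-(6-oxoundecyl)-3,4-dihydro-1H-isochromen-1-one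
Conditions: BCl3 (2.5 equiv), CH2Cl2, −78 → 0 °C; aq NaHCO3
Reagents that add atoms: none
Why: Chelation-controlled Lewis-acid ether cleavage, in which BCl3 is held between the C1 carbonyl oxygen and O8 in a six-membered chelate so that chloride removes only that methyl group, should leave the unchelated C6 methoxy, the ketone, the lactone and C3 unchanged.

**Compound list**

1 | methyl 7-chloro-7-oxoheptanoate | COC(=O)CCCCCC(=O)Cl | starting material
2 | pentylmagnesium bromide | CCCCC[Mg]Br | starting material
3 | methyl 7-oxododecanoate | CCCCCC(=O)CCCCCC(=O)OC | intermediate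
4 | methyl 6-(2-pentyl-1,3-dioxolan-2-yl)hexanoate | CCCCCC1(OCCO1)CCCCCC(=O)OC | intermediate
5 | trimethylsulfoxonium iodide | C[S+](C)(C)=O.[I-] | starting material
6 | dimethylsulfoxonium methylide (formed in the flask, not isolated) | C=S(C)(C)=O | intermediate
7 | 1-(dimethyloxo-λ6-sulfanylidene)-7-(2-pentyl-1,3-dioxolan-2-yl)heptan-2-one | CCCCCC1(OCCO1)CCCCCC(=O)C=S(C)(C)=O | intermediate
8 | 2,4-dimethoxybenzoic acid | COc1ccc(C(=O)O)c(OC)c1 | starting material
9 | 2,4-dimethoxy-6-[2-oxo-7-(2-pentyl-1,3-dioxolan-2-yl)heptyl]benzoic acid (keto acid, not isolated) | CCCCCC1(OCCO1)CCCCCC(=O)Cc1cc(OC)cc(OC)c1C(=O)O | intermediate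
10 | 3-hydroxy-6,8-dimethoxy-3-[5-(2-pentyl-1,3-dioxolan-2-yl)pentyl]-3,4-dihydro-1H-isochromen-1-one (lactol, racemic at C3, not isolated) | CCCCCC1(OCCO1)CCCCCC2(O)Cc3cc(OC)cc(OC)c3C(=O)O2 | intermediate
11 | 6,8-dimethoxy-3-[5-(2-pentyl-1,3-dioxolan-2-yl)pentyl]-1H-isochromen-1-one | CCCCCC1(OCCO1)CCCCCC2=Cc3cc(OC)cc(OC)c3C(=O)O2 | intermediate
12 | (3R)-6,8-dimethoxy-3-[5-(2-pentyl-1,3-dioxolan-2-yl)pentyl]-3,4-dihydro-1H-isochromen-1-one | CCCCCC1(OCCO1)CCCCC[C@@H]2Cc3cc(OC)cc(OC)c3C(=O)O2 | intermediate
13 | (3R)-6,8-dimethoxy-3-(6-oxoundecyl)-3,4-dihydro-1H-isochromen-1-one | CCCCCC(=O)CCCCC[C@@H]1Cc2cc(OC)cc(OC)c2C(=O)O1 | intermediate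
14 | (3R)-8-hydroxy-6-methoxy-3-(6-oxoundecyl)-3,4-dihydro-1H-isochromen-1-one | CCCCCC(=O)CCCCC[C@@H]1Cc2cc(OC)cc(O)c2C(=O)O1 | target

**Step count and risks**

Total: 7 steps. Longest linear sequence: 7 steps (1 → 3 → 4 → 7 → 11 → 12 → 13 → 14).

Steps most likely to fail:

Step 5. The two faces of a C3=C4 bond that carries an unbranched alkyl chain may be poorly distinguished, or the electron-rich enol lactone may be hydrogenated only slowly. The fallback sets the stereocentre by carbonyl reduction instead of alkene hydrogenation. It sets out from 11: NaOMe in MeOH should open the enol lactone to methyl 2,4-dimethoxy-6-[2-oxo-7-(2-pentyl-1,3-dioxolan-2-yl)heptyl]benzoate F1. An (R)-selective NADPH-dependent ketoreductase (isopropanol as terminal reductant, phosphate buffer, 30 °C) should reduce this 1-aryl-2-alkanone to methyl 2-[(2R)-2-hydroxy-7-(2-pentyl-1,3-dioxolan-2-yl)heptyl]-4,6-dimethoxybenzoate F2. Catalytic NaH in THF then lactonises the hydroxy ester, and the fallback comes back to the route at 12.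

Step 4. Carbene transfer from an alkyl-ketone ylide may be sluggish, the dioxolane may be partly hydrolysed by the acid and the water formed, or dehydration of the lactol may stall. The fallback builds the same C4a–C4–C3 unit by enolate chemistry and sets out from 4. 2,4-Dimethoxy-6-methylbenzoic acid F3 (purchased) is doubly deprotonated with LiN(iPr)2 in THF at −78 °C (carboxylate plus lateral benzylic lithiation). The benzylic anion is acylated by ester 4 in a Claisen-type condensation, which should give keto acid 9 after a mildly acidic work-up. Warming 9 with Ac2O and NaOAc (enol lactonisation through the mixed anhydride) brings the fallback back to the route at 11.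

Step 3. Acylation of the methylide by an unactivated aliphatic methyl ester may be slow and allow Claisen self-condensation or incomplete conversion. The fallback raises the acylating power and sets out from 4. LiOH in THF/H2O, with careful acidification to pH 5, should give 6-(2-pentyl-1,3-dioxolan-2-yl)hexanoic acid F4. 1,1'-Carbonyldiimidazole in THF converts it into 1-(1H-imidazol-1-yl)-6-(2-pentyl-1,3-dioxolan-2-yl)hexan-1-one F5. Adding this acyl imidazole to preformed methylide 6 at 0 °C brings the fallback back to the route at 7.

Further compounds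
F1 | step 5 | methyl 2,4-dimethoxy-6-[2-oxo-7-(2-pentyl-1,3-dioxolan-2-yl)heptyl]benzoate | CCCCCC1(OCCO1)CCCCCC(=O)Cc1cc(OC)cc(OC)c1C(=O)OC
F2 | step 5 | methyl 2-[(2R)-2-hydroxy-7-(2-pentyl-1,3-dioxolan-2-yl)heptyl]-4,6-dimethoxybenzoate | CCCCCC1(OCCO1)CCCCC[C@@H](O)Cc1cc(OC)cc(OC)c1C(=O)OC
F3 | step 4 | 2,4-dimethoxy-6-methylbenzoic acid | Cc1cc(OC)cc(OC)c1C(=O)O
F4 | step 3 | 6-(2-pentyl-1,3-dioxolan-2-yl)hexanoic acid | CCCCCC1(OCCO1)CCCCCC(=O)O
F5 | step 3 | 1-(1H-imidazol-1-yl)-6-(2-pentyl-1,3-dioxolan-2-yl)hexan-1-one | CCCCCC1(OCCO1)CCCCCC(=O)n1ccnc1
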